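The dihydrofuran ring is cut between C2 and C3. C3, the benzylic CH2, sits ortho to the ring oxygen O1 on the benzene ring, so it can be the formyl carbon of a salicylaldehyde, while C2 is the OCH2 carbon of that aldehyde's alkyl ether. A chiral cobalt porphyrin turns the tosylhydrazone of 5-bromo-2-[(2R)-3-chloro-2-methylpropoxy]benzaldehyde into a carbene radical at C3 that inserts into the O–CH2 C–H bond, closing the five-membered ring and setting C2 in one operation. The side-chain stereocentre is bought in a C4 bromochloride; the alkyl chloride and aryl bromide then carry the p-coumarate ester and the acrylic acid.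

Key step: step 3

Assumption: (S)-1-bromo-3-chloro-2-methylpropane is taken as a catalogue compound, and both antipodes of the chiral cobalt porphyrin are taken as accessible; the antipode that forms the (2S) ring carbon is identified by running both and is the one used.

Step 1
Reactants: 1 5-bromo-2-hydroxybenzaldehyde (slight excess); 2 (S)-1-bromo-3-chloro-2-methylpropane
Product: 3 5-bromo-2-[(2R)-3-chloro-2-methylpropoxy]benzaldehyde
Conditions: K2CO3, DMF, 70 °C
Reagents that add atoms: none
Why: Williamson ether synthesis, in which the phenoxide should displace bromide (SN2) far faster than chloride at two otherwise equivalent β-branched primary carbons; the stereocentre is not touched (its descriptor changes only by priority), and any product of chloride displacement still carries a reactive C–Br bond and should be consumed to a separable bis-ether by the excess of 1.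

Step 2
Reactants: 3 5-bromo-2-[(2R)-3-chloro-2-methylpropoxy]benzaldehyde
Product: 4 N'-[(E)-{5-bromo-2-[(2R)-3-chloro-2-methylpropoxy]phenyl}methylidene]-4-methylbenzenesulfonohydrazide
Conditions: TsNHNH2, MeOH, rt
Reagents that add atoms: 4-methylbenzenesulfonohydrazide (TsNHNH2), Cc1ccc(cc1)S(=O)(=O)NN
Why: Condensation of the aldehyde with the sulfonyl hydrazide should give the crystalline (E)-N-tosylhydrazone, the bench-stable precursor for Bamford–Stevens diazo release.

Step 3
Reactants: 4 N'-[(E)-{5-bromo-2-[(2R)-3-chloro-2-methylpropoxy]phenyl}methylidene]-4-methylbenzenesulfonohydrazide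
Product: 6 (2S)-5-bromo-2-[(2R)-1-chloropropan-2-yl]-2,3-dihydro-1-benzofuran, via aryldiazomethane 5 (not isolated)
Conditions: [Co(3,5-DitBu-ChenPhyrin)] (2 mol %, D2-symmetric chiral amidoporphyrin complex of divalent cobalt), Cs2CO3, 1,4-dioxane, 60 °C
Reagents that add atoms: none
Why: Bamford–Stevens loss of sulfinate from the hydrazone anion releases aryldiazomethane 5, which the divalent cobalt metalloradical converts with loss of N2 into a benzylic carbene radical on trivalent cobalt; this abstracts a hydrogen atom from the O–CH2 group through a six-membered transition state (1,5-HAT), and the resulting α-aryloxyalkyl radical closes the ring by homolytic substitution at the cobalt-bound carbon, forming the C2–C3 bond and returning the catalyst. The closest known reaction type is the metal-catalysed intramolecular 1,5-C–H insertion (radical C–H alkylation) of 2-alkoxyaryl carbenes generated from N-sulfonylhydrazones, which gives 2-substituted 2,3-dihydrobenzofurans. The dihydrofuran ring closes in a 5-exo-tet radical substitution. The new stereocentre C2 should be set in this ring closure by the chiral cavity of the porphyrin, because the resident side-chain centre carries nearly isosteric CH3 and CH2Cl groups and exerts little bias of its own, so no mismatched pairing is expected; the side-chain centre is not involved and keeps its configuration. The step needs 1,5- over 1,6- or 1,7-hydrogen abstraction, secured by the oxygen-activated and geometrically favoured OCH2 hydrogens, and C–H alkylation over cyclopropanation or dipolar cycloaddition, secured because the substrate carries no alkene (acrylate and coumarate are introduced only afterwards). The C2 epimers are diastereomers, so a minor epimer should be removable by chromatography.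

Step 4
Reactants: 6 (2S)-5-bromo-2-[(2R)-1-chloropropan-2-yl]-2,3-dihydro-1-benzofuran; 7 (E)-p-coumaric acid
Product: 9 (2S)-2-[(2S)-5-bromo-2,3-dihydro-1-benzofuran-2-yl]propyl (2E)-3-(4-hydroxyphenyl)prop-2-enoate, via alkyl iodide 8 (not isolated)
Conditions: KHCO3 (1 equiv per 7), NaI (0.3 equiv), DMF, 80 °C
Reagents that add atoms: sodium iodide, [Na+].[I-] (iodine appears in intermediate 8 only and is released again)
Why: Carboxylate O-alkylation (SN2, Finkelstein-assisted), in which iodide turns the β-branched primary chloride into the more reactive iodide 8 and hydrogen carbonate deprotonates only the carboxylic acid of 7, not its phenol, so the ester should form chemoselectively; no stereocentre lies at the reacting carbon.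

Step 5
Reactants: 9 (2S)-2-[(2S)-5-bromo-2,3-dihydro-1-benzofuran-2-yl]propyl (2E)-3-(4-hydroxyphenyl)prop-2-enoate; 10 acrylic acid
Product: 11 (2E)-3-{(2S)-2-[(2S)-1-{[(2E)-3-(4-hydroxyphenyl)prop-2-enoyl]oxy}propan-2-yl]-2,3-dihydro-1-benzofuran-5-yl}prop-2-enoic acid (CNP0224846.1)
Conditions: Pd(OAc)2 (5 mol %), P(o-tol)3 (12 mol %), Et3N, DMF, 100 °C; then aq. HCl work-up
Reagents that add atoms: none
Why: Mizoroki–Heck reaction, in which oxidative addition of the aryl bromide to zerovalent palladium, insertion of the monosubstituted acrylic acid (far more reactive than the 1,2-disubstituted coumarate alkene) and syn β-hydride elimination should give the (E)-cinnamic acid; the free phenol, the ester and both stereocentres are inert.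

Compound list
1 | 5-bromo-2-hydroxybenzaldehyde (5-bromosalicylaldehyde) | O=Cc1cc(Br)ccc1O | starting material
2 | (S)-1-bromo-3-chloro-2-methylpropane | C[C@@H](CCl)CBr | starting material
3 | 5-bromo-2-[(2R)-3-chloro-2-methylpropoxy]benzaldehyde | C[C@@H](CCl)COc1ccc(Br)cc1C=O | intermediate
4 | N'-[(E)-{5-bromo-2-[(2R)-3-chloro-2-methylpropoxy]phenyl}methylidene]-4-methylbenzenesulfonohydrazide | C[C@@H](CCl)COc1ccc(Br)cc1/C=N/NS(=O)(=O)c1ccc(C)cc1 | intermediate
5 | 4-bromo-1-[(2R)-3-chloro-2-methylpropoxy]-2-(diazomethyl)benzene | C[C@@H](CCl)COc1ccc(Br)cc1C=[N+]=[N-] | intermediate (not isolated)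
6 | (2S)-5-bromo-2-[(2R)-1-chloropropan-2-yl]-2,3-dihydro-1-benzofuran | C[C@@H](CCl)[C@@H]1Cc2cc(Br)ccc2O1 | intermediate
7 | (E)-p-coumaric acid, (2E)-3-(4-hydroxyphenyl)prop-2-enoic acid | O=C(O)/C=C/c1ccc(O)cc1 | starting material
8 | (2S)-5-bromo-2-[(2R)-1-iodopropan-2-yl]-2,3-dihydro-1-benzofuran | C[C@@H](CI)[C@@H]1Cc2cc(Br)ccc2O1 | intermediate (not isolated)
9 | (2S)-2-[(2S)-5-bromo-2,3-dihydro-1-benzofuran-2-yl]propyl (2E)-3-(4-hydroxyphenyl)prop-2-enoate | C[C@@H](COC(=O)/C=C/c1ccc(O)cc1)[C@@H]1Cc2cc(Br)ccc2O1 | intermediate
10 | acrylic acid | C=CC(=O)O | starting material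
11 | (2E)-3-{(2S)-2-[(2S)-1-{[(2E)-3-(4-hydroxyphenyl)prop-2-enoyl]oxy}propan-2-yl]-2,3-dihydro-1-benzofuran-5-yl}prop-2-enoic acid | C[C@@H](COC(=O)/C=C/c1ccc(O)cc1)[C@@H]1Cc2cc(/C=C/C(=O)O)ccc2O1 | target

Total step count: 5. Longest linear sequence: 5 steps (1 or 2 to 11).

Steps most likely to fail

Step 3. The catalyst's control over the face on which the ring closes may be too weak, so that both C2 configurations form in comparable amounts; carbene dimerisation or azine formation may also erode the yield. Fallback, from 4 back to 6: hydrazone 4 is cyclised without stereocontrol using the achiral cobalt porphyrin [Co(TPP)] (divalent cobalt) and Cs2CO3 in 1,4-dioxane, which should give 6 mixed with its C2 epimer, (2R)-5-bromo-2-[(2R)-1-chloropropan-2-yl]-2,3-dihydro-1-benzofuran F1. The mixture is dehydrogenated with DDQ (1,4-dioxane, reflux) to 5-bromo-2-[(2R)-1-chloropropan-2-yl]-1-benzofuran F2. C2 is then set by enantioselective hydrogenation of the furan ring with a chiral ruthenium N-heterocyclic carbene catalyst (from [Ru(cod)(2-methylallyl)2], SINpEt·HBF4 of the appropriate handedness and KOtBu; H2, hexane), which returns 6.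

Step 4. Substitution at the β-branched CH2Cl carbon may be slow, so that phenoxide O-alkylation or elimination takes over at the temperature required. Fallback, from 6 back to 9: the chloride is displaced (via iodide 8) by the small, phenol-free nucleophile acetate (KOAc, NaI, DMSO, 100 °C) to give (2S)-2-[(2S)-5-bromo-2,3-dihydro-1-benzofuran-2-yl]propyl acetate F3. Methanolysis (K2CO3, MeOH, rt) gives (2S)-2-[(2S)-5-bromo-2,3-dihydro-1-benzofuran-2-yl]propan-1-ol F4. A Mitsunobu esterification with 7 (PPh3, DIAD, THF, 0 °C to rt), in which the carboxylic acid reacts in preference to the less acidic phenol, should then give 9.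

Step 5. The coumarate alkene may compete as the Heck acceptor, or the free acid and phenol may inhibit the catalyst, leaving incomplete coupling or oligomeric material. Fallback, from 6 to 11: the Heck coupling is moved ahead of the esterification and run on chloride 6 with tert-butyl acrylate (Pd(OAc)2, P(o-tol)3, Et3N, DMF, 100 °C) to give tert-butyl (2E)-3-{(2S)-2-[(2R)-1-chloropropan-2-yl]-2,3-dihydro-1-benzofuran-5-yl}prop-2-enoate F5. Alkylation of 7 (KHCO3, NaI, DMF, 80 °C) proceeds through the in-flask iodide tert-butyl (2E)-3-{(2S)-2-[(2R)-1-iodopropan-2-yl]-2,3-dihydro-1-benzofuran-5-yl}prop-2-enoate F6 to the diester tert-butyl (2E)-3-{(2S)-2-[(2S)-1-{[(2E)-3-(4-hydroxyphenyl)prop-2-enoyl]oxy}propan-2-yl]-2,3-dihydro-1-benzofuran-5-yl}prop-2-enoate F7. TFA in CH2Cl2 at rt then removes the tert-butyl group to give 11.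

Further compounds
F1 | step 3 | (2R)-5-bromo-2-[(2R)-1-chloropropan-2-yl]-2,3-dihydro-1-benzofuran | C[C@@H](CCl)[C@H]1Cc2cc(Br)ccc2O1
F2 | step 3 | 5-bromo-2-[(2R)-1-chloropropan-2-yl]-1-benzofuran | C[C@@H](CCl)c1cc2cc(Br)ccc2o1
F3 | step 4 | (2S)-2-[(2S)-5-bromo-2,3-dihydro-1-benzofuran-2-yl]propyl acetate | C[C@@H](COC(C)=O)[C@@H]1Cc2cc(Br)ccc2O1
F4 | step 4 | (2S)-2-[(2S)-5-bromo-2,3-dihydro-1-benzofuran-2-yl]propan-1-ol | C[C@@H](CO)[C@@H]1Cc2cc(Br)ccc2O1
F5 | step 5 | tert-butyl (2E)-3-{(2S)-2-[(2R)-1-chloropropan-2-yl]-2,3-dihydro-1-benzofuran-5-yl}prop-2-enoate | C[C@@H](CCl)[C@@H]1Cc2cc(/C=C/C(=O)OC(C)(C)C)ccc2O1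
F6 | step 5 | tert-butyl (2E)-3-{(2S)-2-[(2R)-1-iodopropan-2-yl]-2,3-dihydro-1-benzofuran-5-yl}prop-2-enoate | C[C@@H](CI)[C@@H]1Cc2cc(/C=C/C(=O)OC(C)(C)C)ccc2O1
F7 | step 5 | tert-butyl (2E)-3-{(2S)-2-[(2S)-1-{[(2E)-3-(4-hydroxyphenyl)prop-2-enoyl]oxy}propan-2-yl]-2,3-dihydro-1-benzofuran-5-yl}prop-2-enoate | C[C@@H](COC(=O)/C=C/c1ccc(O)cc1)[C@@H]1Cc2cc(/C=C/C(=O)OC(C)(C)C)ccc2O1
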